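**Plan**

- Numbering: C1 quaternary ring-fusion carbon (CH3), C2–C3 ring CH2, C4 isopropyl carbinol, C5 ring-fusion CH, C6 acyloxy CH, C7 CH2, C8(CH3)=C9, C10 CH2; β is the face of the C1 methyl.
- Retrosynthesis cuts, in order, the C6–O ester bond (p-coumarate), the C4–isopropyl bond (C4 ketone, carried as a dioxolane), and the ring bonds C7–C8 and C1–C10 of the seven-membered ring.
- Enabling feature: the cycloheptene ring C8–C9–C10–C1–C5–C6–C7 divides into a three-carbon piece C8–C9–C10 and a four-carbon piece C7–C6–C5–C1 ending at the quaternary carbon shared with the cyclopentane. These correspond to a vinylcarbenoid (ester at C8 as the later methyl) and a 2-vinylcyclopentene.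
- Forward: the five-membered ring comes from 3-methylcyclopentenone (bromination, ketal, vinylation); the seven-membered ring closes by cyclopropanation/Cope rearrangement; then C5=C6 hydroboration, ester-to-methyl reduction, ketone release, isopropyl addition and acylation follow.
- Stereochemistry: C1 from the chiral dirhodium prolinate (cyclopropane configuration relayed by a boat Cope shift); C5 and C6 from syn hydroboration on the α face; C4 from α-face addition to the ketone; the E alkene comes with p-coumaric acid.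

Key step: step 7

Assumption: the sense of induction is taken from the empirical rule that Rh2(S-DOSP)4 gives (1R,2S)-cyclopropanes from styrene and methyl aryldiazoacetates; applied to this diene and vinylcarbenoid, that rule assigns the (1S,2S)-divinylcyclopropane, and hence (R)-C1, to Rh2(S-DOSP)4, which is therefore specified (the rule is recalled, not derived here, and the antipodal catalyst would give the antipode).

**Step 1**
Reactants: 1 3-methylcyclopent-2-en-1-one
Product: 3 2-bromo-3-methylcyclopent-2-en-1-one, via trans-2,3-dibromo-3-methylcyclopentanone 2 (not isolated)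
Conditions: Br2, CH2Cl2, 0 °C; then Et3N, 0 °C → rt
Reagents that add atoms: bromine, BrBr
Why: Bromination–dehydrobromination of a cyclic enone: bromine adds across the alkene and triethylamine removes the acidic α-proton with loss of the β-bromide, the standard entry to 2-bromocycloalkenones.

**Step 2**
Reactants: 3 2-bromo-3-methylcyclopent-2-en-1-one
Product: 4 6-bromo-7-methyl-1,4-dioxaspiro[4.4]non-6-ene
Conditions: HOCH2CH2OH, p-TsOH·H2O (cat.), benzene, reflux, Dean–Stark
Reagents that add atoms: ethylene glycol, OCCO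
Why: Acid-catalysed dioxolane formation with azeotropic removal of water, the usual protection of 2-bromocycloalkenones, masks the ketone for the later carbenoid and hydride steps.

**Step 3**
Reactants: 4 6-bromo-7-methyl-1,4-dioxaspiro[4.4]non-6-ene; 5 vinylboronic acid pinacol ester
Product: 6 7-methyl-6-vinyl-1,4-dioxaspiro[4.4]non-6-ene
Conditions: PdCl2(dppf) (5 mol %), K2CO3, 1,4-dioxane/H2O, 80 °C
Reagents that add atoms: none
Why: Suzuki–Miyaura coupling of the alkenyl bromide with the vinylboronate under aqueous carbonate, to which the dioxolane is inert, installs the C6=C7 vinyl group of the diene.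

**Step 4**
Reactants: 7 methyl acetoacetate
Product: 8 methyl 2-diazo-3-oxobutanoate
Conditions: 4-acetamidobenzenesulfonyl azide, Et3N, MeCN, 0 °C → rt
Reagents that add atoms: 4-acetamidobenzenesulfonyl azide, CC(=O)Nc1ccc(cc1)S(=O)(=O)N=[N+]=[N-]
Why: Regitz diazo transfer from the sulfonyl azide to the doubly activated methylene.

**Step 5**
Reactants: 8 methyl 2-diazo-3-oxobutanoate
Product: 9 methyl 2-diazo-3-hydroxybutanoate (racemic)
Conditions: NaBH4, MeOH, 0 °C
Reagents that add atoms: none
Why: Borohydride reduction takes the ketone only and leaves the diazo ester; the racemic carbinol centre is destroyed in step 6.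

**Step 6**
Reactants: 9 methyl 2-diazo-3-hydroxybutanoate
Product: 10 methyl 2-diazobut-3-enoate
Conditions: POCl3, Et3N, CH2Cl2, 0 °C; cold pentane extraction, used at once
Reagents that add atoms: none
Why: Phosphorylation of the alcohol and amine-mediated β-elimination (dehydration) give the vinyldiazoacetate, which is kept cold and used immediately because it cyclises to a pyrazole on standing.

**Step 7**
Reactants: 6 7-methyl-6-vinyl-1,4-dioxaspiro[4.4]non-6-ene; 10 methyl 2-diazobut-3-enoate
Product: 12 methyl (8aR)-8a-methyl-3-oxo-1,2,3,5,8,8a-hexahydroazulene-6-carboxylate 3-(ethylene ketal), via cis-divinylcyclopropane 11 (not isolated)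
Conditions: Rh2(S-DOSP)4 [dirhodium tetrakis((S)-N-(4-dodecylbenzenesulfonyl)prolinate)] (1 mol %), hexanes, −78 °C → rt, 10 (2 equiv) added over 2 h; then toluene, 80 °C
Reagents that add atoms: none
Why: The rhodium carbenoid formed from 10 by loss of N2 cyclopropanates the unhindered monosubstituted vinyl group of 6 (C7–C8 and the temporary C6–C8 bond) and, as is general for vinyl/ester carbenoids, places the alkene substituent cis to the carbenoid vinyl group and trans to the ester, giving cis-divinylcyclopropane 11. A [3,3]-sigmatropic (Cope) shift through a boat transition state then breaks C6–C8 and forms C1–C10, so the seven-membered ring is closed in a six-electron pericyclic step and the sequence is a formal (4+3) annulation; the closest known reaction is the tandem cyclopropanation/Cope rearrangement of vinyldiazoacetates with dienes, including dienes with a fully substituted terminus. The only new stereocentre, quaternary C1, is controlled by the cyclopropane configuration, which the chiral prolinate ligands set by enantioface selection at the vinyl group; in the boat the C1 methyl lies inside and the ring CH2 outside, so (1S,2S)-11 can deliver only (R)-C1. The step needs site selectivity (terminal vinyl over the tetrasubstituted ring alkene, secured by sterics), cis diastereoselectivity (inherent to this carbenoid class) and enantioselectivity (catalyst, low temperature, hydrocarbon solvent). Warming is planned because the inward C1 methyl raises the barrier of the rearrangement.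

**Step 8**
Reactants: 12 methyl (8aR)-8a-methyl-3-oxo-1,2,3,5,8,8a-hexahydroazulene-6-carboxylate 3-(ethylene ketal)
Product: 14 methyl (3aS,4S,8aR)-4-hydroxy-8a-methyl-3-oxo-1,2,3,3a,4,5,8,8a-octahydroazulene-6-carboxylate 3-(ethylene ketal), via C6-boranyl ketal ester 13 (not isolated)
Conditions: BH3·SMe2, THF, 0 °C → rt; then NaBO3·4H2O, THF/H2O, rt
Reagents that add atoms: NaBO3·4H2O, [Na+].[Na+].O[B-]1(O)OO[B-](O)(O)OO1
Why: Hydroboration–oxidation: the electron-rich C5=C6 alkene should react ahead of the ester-deactivated C8=C9 alkene, boron going to the less substituted C6 and hydrogen to C5 in a syn addition on the α face opposite the C1 methyl (the pattern of steroidal 5-enes), and oxidation with retention gives 5α-H/6α-OH, i.e. the trans ring fusion and the C6 carbinol configuration.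

**Step 9**
Reactants: 14 methyl (3aS,4S,8aR)-4-hydroxy-8a-methyl-3-oxo-1,2,3,3a,4,5,8,8a-octahydroazulene-6-carboxylate 3-(ethylene ketal)
Product: 15 methyl (3aS,4S,8aR)-4-(tert-butyldimethylsilyloxy)-8a-methyl-3-oxo-1,2,3,3a,4,5,8,8a-octahydroazulene-6-carboxylate 3-(ethylene ketal)
Conditions: TBSOTf, 2,6-lutidine, CH2Cl2, −78 → 0 °C
Reagents that add atoms: tert-butyldimethylsilyl triflate, CC(C)(C)[Si](C)(C)OS(=O)(=O)C(F)(F)F
Why: Silyl triflate silylation of the hindered secondary alcohol under hindered-base buffering leaves dioxolane and enoate untouched and protects C6–OH through the hydride and organometallic steps.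

**Step 10**
Reactants: 15 methyl (3aS,4S,8aR)-4-(tert-butyldimethylsilyloxy)-8a-methyl-3-oxo-1,2,3,3a,4,5,8,8a-octahydroazulene-6-carboxylate 3-(ethylene ketal)
Product: 16 (3aS,4S,8aR)-4-(tert-butyldimethylsilyloxy)-6-(hydroxymethyl)-8a-methyl-2,3a,4,5,8,8a-hexahydroazulen-3(1H)-one ethylene ketal
Conditions: i-Bu2AlH, CH2Cl2, −78 °C; aq. potassium sodium tartrate
Reagents that add atoms: none
Why: 1,2-Reduction of the conjugated ester by diisobutylaluminium hydride at low temperature gives the allylic alcohol without touching ketal or silyl ether.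

**Step 11**
Reactants: 16 (3aS,4S,8aR)-4-(tert-butyldimethylsilyloxy)-6-(hydroxymethyl)-8a-methyl-2,3a,4,5,8,8a-hexahydroazulen-3(1H)-one ethylene ketal
Product: 18 (3aS,4S,8aR)-4-(tert-butyldimethylsilyloxy)-6,8a-dimethyl-2,3a,4,5,8,8a-hexahydroazulen-3(1H)-one ethylene ketal, via allylic sulfate pyridinium salt 17 (not isolated)
Conditions: SO3·pyridine, THF, 0 °C; then LiAlH4, THF, 0 °C → rt
Reagents that add atoms: none
Why: Deoxygenation of a primary allylic alcohol through its sulfate monoester, which LiAlH4 displaces directly (SN2) without allylic transposition, turns the former ester carbon into the C8 methyl.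

**Step 12**
Reactants: 18 (3aS,4S,8aR)-4-(tert-butyldimethylsilyloxy)-6,8a-dimethyl-2,3a,4,5,8,8a-hexahydroazulen-3(1H)-one ethylene ketal
Product: 19 (3aS,4S,8aR)-4-(tert-butyldimethylsilyloxy)-6,8a-dimethyl-2,3a,4,5,8,8a-hexahydroazulen-3(1H)-one
Conditions: pyridinium p-toluenesulfonate, acetone/H2O, 50 °C
Reagents that add atoms: water, O
Why: Mild acid-catalysed ketal hydrolysis releases the C4 ketone while the secondary silyl ether and the ring alkene survive, the weak acid being chosen to avoid enolisation toward C5.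

**Step 13**
Reactants: 19 (3aS,4S,8aR)-4-(tert-butyldimethylsilyloxy)-6,8a-dimethyl-2,3a,4,5,8,8a-hexahydroazulen-3(1H)-one
Product: 20 (3R,3aS,4S,8aR)-4-(tert-butyldimethylsilyloxy)-6,8a-dimethyl-3-(propan-2-yl)-1,2,3,3a,4,5,8,8a-octahydroazulen-3-ol
Conditions: i-PrMgCl, CeCl3, THF, −78 → 0 °C
Reagents that add atoms: isopropylmagnesium chloride, CC(C)[Mg]Cl
Why: Organocerium 1,2-addition suppresses enolisation and β-hydride reduction of the hindered cyclopentanone, and the reagent should approach C4 on the α face, away from the 1,3-related pseudo-axial C1 methyl, so the new hydroxyl is β (cis to that methyl) and the isopropyl α.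

**Step 14**
Reactants: 20 (3R,3aS,4S,8aR)-4-(tert-butyldimethylsilyloxy)-6,8a-dimethyl-3-(propan-2-yl)-1,2,3,3a,4,5,8,8a-octahydroazulen-3-ol
Product: 21 (3R,3aS,4S,8aR)-6,8a-dimethyl-3-(propan-2-yl)-1,2,3,3a,4,5,8,8a-octahydroazulene-3,4-diol
Conditions: Bu4NF, THF, rt → 45 °C
Reagents that add atoms: none
Why: Fluoride cleavage of the silyl ether frees the C6 hydroxyl; the tertiary alcohol and the alkene are inert.

**Step 15**
Reactants: 22 p-coumaric acid
Product: 24 (E)-3-[4-(tert-butyldimethylsilyloxy)phenyl]prop-2-enoic acid, via bis-silylated coumarate 23 (not isolated)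
Conditions: TBSCl, imidazole, DMF, rt; then AcOH/THF/H2O, rt
Reagents that add atoms: tert-butyldimethylsilyl chloride, CC(C)(C)[Si](C)(C)Cl
Why: Silylation of both acidic oxygens followed by selective hydrolysis of the labile silyl ester leaves the phenol masked and the acid free, with the E alkene untouched.

**Step 16**
Reactants: 21 (3R,3aS,4S,8aR)-6,8a-dimethyl-3-(propan-2-yl)-1,2,3,3a,4,5,8,8a-octahydroazulene-3,4-diol; 24 (E)-3-[4-(tert-butyldimethylsilyloxy)phenyl]prop-2-enoic acid
Product: 25 (3R,3aS,4S,8aR)-3-hydroxy-6,8a-dimethyl-3-(propan-2-yl)-1,2,3,3a,4,5,8,8a-octahydroazulen-4-yl (E)-3-[4-(tert-butyldimethylsilyloxy)phenyl]prop-2-enoate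
Conditions: DCC, DMAP (cat.), CH2Cl2, 0 °C → rt
Reagents that add atoms: none
Why: Steglich esterification: the carbodiimide-activated acid acylates the secondary C6 hydroxyl, the tertiary C4 hydroxyl being too hindered to compete.

**Step 17**
Reactants: 25 (3R,3aS,4S,8aR)-3-hydroxy-6,8a-dimethyl-3-(propan-2-yl)-1,2,3,3a,4,5,8,8a-octahydroazulen-4-yl (E)-3-[4-(tert-butyldimethylsilyloxy)phenyl]prop-2-enoate
Product: 26 (3R,3aS,4S,8aR)-3-hydroxy-6,8a-dimethyl-3-(propan-2-yl)-1,2,3,3a,4,5,8,8a-octahydroazulen-4-yl (E)-3-(4-hydroxyphenyl)prop-2-enoate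
Conditions: Bu4NF, AcOH, THF, 0 °C
Reagents that add atoms: none
Why: Buffered fluoride removes the aryl silyl ether far faster than it can attack the cinnamate ester, giving the target.

**Compound list**

1 | 3-methylcyclopent-2-en-1-one | CC1=CC(=O)CC1 | starting material
2 | trans-2,3-dibromo-3-methylcyclopentan-1-one (racemic, one enantiomer drawn) | C[C@@]1(Br)CCC(=O)[C@H]1Br | intermediate
3 | 2-bromo-3-methylcyclopent-2-en-1-one | CC1=C(Br)C(=O)CC1 | intermediate
4 | 6-bromo-7-methyl-1,4-dioxaspiro[4.4]non-6-ene | CC1=C(Br)C2(CC1)OCCO2 | intermediate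
5 | vinylboronic acid pinacol ester | C=CB1OC(C)(C)C(C)(C)O1 | starting material
6 | 7-methyl-6-vinyl-1,4-dioxaspiro[4.4]non-6-ene | CC1=C(C=C)C2(CC1)OCCO2 | intermediate
7 | methyl acetoacetate | CC(=O)CC(=O)OC | starting material
8 | methyl 2-diazo-3-oxobutanoate | CC(=O)C(=[N+]=[N-])C(=O)OC | intermediate
9 | methyl 2-diazo-3-hydroxybutanoate (racemic) | CC(O)C(=[N+]=[N-])C(=O)OC | intermediate
10 | methyl 2-diazobut-3-enoate | C=CC(=[N+]=[N-])C(=O)OC | intermediate
11 | methyl (1S,2S)-2-(7-methyl-1,4-dioxaspiro[4.4]non-6-en-6-yl)-1-vinylcyclopropane-1-carboxylate | COC(=O)[C@]1(C=C)C[C@H]1C1=C(C)CCC12OCCO2 | intermediate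
12 | methyl (8aR)-8a-methyl-3-oxo-1,2,3,5,8,8a-hexahydroazulene-6-carboxylate 3-(ethylene ketal) | COC(=O)C1=CC[C@@]2(C)CCC3(OCCO3)C2=CC1 | intermediate
13 | methyl (3aR,4S,8aR)-4-boranyl-8a-methyl-3-oxo-1,2,3,3a,4,5,8,8a-octahydroazulene-6-carboxylate 3-(ethylene ketal) | COC(=O)C1=CC[C@@]2(C)CCC3(OCCO3)[C@@H]2[C@@H](B)C1 | intermediate
14 | methyl (3aS,4S,8aR)-4-hydroxy-8a-methyl-3-oxo-1,2,3,3a,4,5,8,8a-octahydroazulene-6-carboxylate 3-(ethylene ketal) | COC(=O)C1=CC[C@@]2(C)CCC3(OCCO3)[C@@H]2[C@@H](O)C1 | intermediate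
15 | methyl (3aS,4S,8aR)-4-(tert-butyldimethylsilyloxy)-8a-methyl-3-oxo-1,2,3,3a,4,5,8,8a-octahydroazulene-6-carboxylate 3-(ethylene ketal) | COC(=O)C1=CC[C@@]2(C)CCC3(OCCO3)[C@@H]2[C@@H](O[Si](C)(C)C(C)(C)C)C1 | intermediate
16 | (3aS,4S,8aR)-4-(tert-butyldimethylsilyloxy)-6-(hydroxymethyl)-8a-methyl-2,3a,4,5,8,8a-hexahydroazulen-3(1H)-one ethylene ketal | OCC1=CC[C@@]2(C)CCC3(OCCO3)[C@@H]2[C@@H](O[Si](C)(C)C(C)(C)C)C1 | intermediate
17 | pyridinium sulfate monoester of 16 (sulfate on the primary allylic oxygen) | [O-]S(=O)(=O)OCC1=CC[C@@]2(C)CCC3(OCCO3)[C@@H]2[C@@H](O[Si](C)(C)C(C)(C)C)C1.c1cc[nH+]cc1 | intermediate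
18 | (3aS,4S,8aR)-4-(tert-butyldimethylsilyloxy)-6,8a-dimethyl-2,3a,4,5,8,8a-hexahydroazulen-3(1H)-one ethylene ketal | CC1=CC[C@@]2(C)CCC3(OCCO3)[C@@H]2[C@@H](O[Si](C)(C)C(C)(C)C)C1 | intermediate
19 | (3aS,4S,8aR)-4-(tert-butyldimethylsilyloxy)-6,8a-dimethyl-2,3a,4,5,8,8a-hexahydroazulen-3(1H)-one | CC1=CC[C@@]2(C)CCC(=O)[C@@H]2[C@@H](O[Si](C)(C)C(C)(C)C)C1 | intermediate
20 | (3R,3aS,4S,8aR)-4-(tert-butyldimethylsilyloxy)-6,8a-dimethyl-3-(propan-2-yl)-1,2,3,3a,4,5,8,8a-octahydroazulen-3-ol | CC1=CC[C@@]2(C)CC[C@@](O)(C(C)C)[C@@H]2[C@@H](O[Si](C)(C)C(C)(C)C)C1 | intermediate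
21 | (3R,3aS,4S,8aR)-6,8a-dimethyl-3-(propan-2-yl)-1,2,3,3a,4,5,8,8a-octahydroazulene-3,4-diol | CC1=CC[C@@]2(C)CC[C@@](O)(C(C)C)[C@@H]2[C@@H](O)C1 | intermediate
22 | p-coumaric acid | O=C(O)/C=C/c1ccc(O)cc1 | starting material
23 | tert-butyldimethylsilyl (E)-3-[4-(tert-butyldimethylsilyloxy)phenyl]prop-2-enoate | CC(C)(C)[Si](C)(C)OC(=O)/C=C/c1ccc(O[Si](C)(C)C(C)(C)C)cc1 | intermediate
24 | (E)-3-[4-(tert-butyldimethylsilyloxy)phenyl]prop-2-enoic acid | O=C(O)/C=C/c1ccc(O[Si](C)(C)C(C)(C)C)cc1 | intermediate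
25 | (3R,3aS,4S,8aR)-3-hydroxy-6,8a-dimethyl-3-(propan-2-yl)-1,2,3,3a,4,5,8,8a-octahydroazulen-4-yl (E)-3-[4-(tert-butyldimethylsilyloxy)phenyl]prop-2-enoate | CC1=CC[C@@]2(C)CC[C@@](O)(C(C)C)[C@@H]2[C@@H](OC(=O)/C=C/c2ccc(O[Si](C)(C)C(C)(C)C)cc2)C1 | intermediate
26 | (3R,3aS,4S,8aR)-3-hydroxy-6,8a-dimethyl-3-(propan-2-yl)-1,2,3,3a,4,5,8,8a-octahydroazulen-4-yl (E)-3-(4-hydroxyphenyl)prop-2-enoate | CC1=CC[C@@]2(C)CC[C@@](O)(C(C)C)[C@@H]2[C@@H](OC(=O)/C=C/c2ccc(O)cc2)C1 | target

**Step count**

Total steps: 17. Longest linear sequence: 13 steps (steps 1–3 or 4–6, then 7–14, 16 and 17).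

**Steps most likely to fail**

Step 7. The labile unsubstituted vinyldiazoacetate may dimerise or close to a pyrazole faster than its carbenoid is captured by the crowded, twisted diene; enantioface selection may erode; and the rearrangement may stall with the methyl inside the boat. The fallback sets out from 8 and 6 and returns at 12. Silylation of 8 (TBSOTf, Et3N, CH2Cl2) gives the storable methyl 3-(tert-butyldimethylsilyloxy)-2-diazobut-3-enoate F1. With the enantiomer of Rh2(PTAD)4 matched to (R)-C1, in hexanes, F1 and 6 should give, through the siloxy divinylcyclopropane F2, the silyl enol ether cycloadduct F3. CsF and PhNTf2 convert F3 into the enol triflate F4, and palladium-catalysed formate reduction (Pd(OAc)2, PPh3, HCO2H, Et3N, DMF) removes the triflate to give 12.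

Step 8. Borane may also attack the conjugated ester or its alkene, and discrimination between the two faces of C5=C6 may be incomplete. The fallback sets out from 12 and returns at 14. NaHCO3-buffered mCPBA in CH2Cl2 should epoxidise only the electron-rich C5=C6 alkene, on the α face, to give the epoxy ester F5. Cp2TiCl (from Cp2TiCl2 and Zn) with 1,4-cyclohexadiene in THF then opens the epoxide homolytically at the tertiary C5, and hydrogen-atom transfer on the α face gives 14 (anti-Markovnikov reductive epoxide opening).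

Step 13. The branched reagent may enolise the hindered ketone toward C5 or C3 or reduce it by β-hydride transfer instead of adding. The fallback sets out from 19 and returns at 20. Isopropenylmagnesium bromide with CeCl3, an sp2 nucleophile without a transferable β-hydride, adds on the same face to give the isopropenyl carbinol F6. Its 1,1-disubstituted alkene is then hydrogenated selectively over the trisubstituted ring alkene with RhCl(PPh3)3 under H2 in benzene, giving 20.

**Further compounds**

F1 | step 7 | methyl 3-(tert-butyldimethylsilyloxy)-2-diazobut-3-enoate | C=C(O[Si](C)(C)C(C)(C)C)C(=[N+]=[N-])C(=O)OC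
F2 | step 7 | methyl (1R,2S)-1-[1-(tert-butyldimethylsilyloxy)vinyl]-2-(7-methyl-1,4-dioxaspiro[4.4]non-6-en-6-yl)cyclopropane-1-carboxylate | COC(=O)[C@]1(C(=C)O[Si](C)(C)C(C)(C)C)C[C@H]1C1=C(C)CCC12OCCO2
F3 | step 7 | methyl (8aR)-7-(tert-butyldimethylsilyloxy)-8a-methyl-3-oxo-1,2,3,5,8,8a-hexahydroazulene-6-carboxylate 3-(ethylene ketal) | COC(=O)C1=C(O[Si](C)(C)C(C)(C)C)C[C@@]2(C)CCC3(OCCO3)C2=CC1
F4 | step 7 | methyl (8aR)-8a-methyl-3-oxo-7-(trifluoromethanesulfonyloxy)-1,2,3,5,8,8a-hexahydroazulene-6-carboxylate 3-(ethylene ketal) | COC(=O)C1=C(OS(=O)(=O)C(F)(F)F)C[C@@]2(C)CCC3(OCCO3)C2=CC1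
F5 | step 8 | methyl (3aR,4S,8aR)-3a,4-epoxy-8a-methyl-3-oxo-1,2,3,3a,4,5,8,8a-octahydroazulene-6-carboxylate 3-(ethylene ketal) | COC(=O)C1=CC[C@@]2(C)CCC3(OCCO3)[C@@]24O[C@H]4C1
F6 | step 13 | (3S,3aS,4S,8aR)-4-(tert-butyldimethylsilyloxy)-6,8a-dimethyl-3-(prop-1-en-2-yl)-1,2,3,3a,4,5,8,8a-octahydroazulen-3-ol | CC1=CC[C@@]2(C)CC[C@@](O)(C(C)=C)[C@@H]2[C@@H](O[Si](C)(C)C(C)(C)C)C1
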